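The four stereocentres C5, C6, C7 and C10 lie in a row on ring B around the C8=C9 alkene, so ring B is disconnected at C5–C10 and C6–C7 into a C7=C8–C9=C10 diene and a C5=C6 dienophile joined through C1–C4. One thermal type-1 intramolecular Diels–Alder reaction of an acyclic (5Z,7E,9E)-triene therefore closes rings A and B and sets all four centres; boron on C6 is then exchanged for the axial 6β-oxygen with retention. The precursor carries the (7E,9E)-dienyl isovalerate, the (5Z)-alkenylboronate as its threo-butane-2,3-diol ester, the C4 gem-dimethyl tether and the (13E)-enoate side chain as a 2-(trimethylsilyl)ethyl ester.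

Key step: step 15

Remark: labdane numbering is used throughout; the (5Z,7E,9E) geometry was checked against the target (5α-H, 6β-O, 7α-O, 10β-CH3) and no structure needed correction; the acid is carried as a 2-(trimethylsilyl)ethyl (TMSE) ester, not an alkenyl ester such as allyl, whose C=C would be attacked in the hydroborations of steps 10 and 14; the sense of the facial bias from the boron diol cannot be predicted, so the diol enantiomer that favours the 5α-H/10β-CH3 series is chosen by trial and the diastereomers formed in step 15 are to be separated.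

Step 1
Reactants: 1 2,2-dimethylpent-4-enal
Product: 2 dibromoalkene (1,1-dibromo-3,3-dimethylhexa-1,5-diene)
Conditions: CBr4, PPh3, CH2Cl2, 0 °C
Reagents that add atoms: carbon tetrabromide, BrC(Br)(Br)Br
Why: Corey–Fuchs dibromo-olefination (Wittig-type reaction of Ph3P=CBr2) should work cleanly on this non-enolisable neopentyl aldehyde and brings in C6 without touching the terminal alkene.

Step 2
Reactants: 2 dibromoalkene
Product: 4 silylated enyne (trimethyl(3,3-dimethylhex-5-en-1-yn-1-yl)silane), via lithium acetylide 3 (not isolated)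
Conditions: n-BuLi (2.1 equiv), THF, −78 → 0 °C; then TMSCl, −78 °C → rt
Reagents that add atoms: chlorotrimethylsilane, C[Si](C)(C)Cl
Why: Br/Li exchange and Fritsch–Buttenberg–Wiechell rearrangement (second stage of the Corey–Fuchs alkyne synthesis) give the lithium acetylide, whose C-silylation in the same flask masks the alkyne against the later hydroborations and avoids handling the volatile free enyne.

Step 3
Reactants: 5 but-2-yn-1-ol; 6 isopropenylmagnesium bromide
Product: 8 iododienol ((2Z)-3-iodo-2-(prop-1-en-2-yl)but-2-en-1-ol), via cyclic alkenylmagnesium alkoxide 7 (not isolated)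
Conditions: 6 (3.5 equiv), THF, reflux; then I2, −40 → 0 °C
Reagents that add atoms: iodine, II
Why: Alkoxide-directed anti-carbomagnesiation of a propargylic alcohol by an alkenyl Grignard reagent puts the isopropenyl group (C8, C7, C17) on the proximal carbon C9 and magnesium on C10 inside a five-membered chelate, and iodinolysis with retention fixes the tetrasubstituted C9=C10 alkene with iodine cis to CH2OH (C11) and the C20 methyl cis to C8.

Step 4
Reactants: 4 silylated enyne; 8 iododienol
Product: 10 dienol ((2Z)-3,7,7-trimethyl-2-(prop-1-en-2-yl)-9-(trimethylsilyl)non-2-en-8-yn-1-ol), via alkylborane 9 (not isolated)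
Conditions: 9-BBN, THF, 0 °C → rt; then 8, PdCl2(dppf) (5 mol %), K3PO4 (aq), THF/DMF, rt
Reagents that add atoms: none
Why: 9-BBN adds only to the terminal alkene of 4 (the silylalkyne is inert) and B-alkyl Suzuki–Miyaura coupling with the alkenyl iodide proceeds with retention, so the C1 tether ends cis to C11 on the C9=C10 alkene.

Step 5
Reactants: 10 dienol
Product: 11 allylic bromide ((2Z)-1-bromo-3,7,7-trimethyl-2-(prop-1-en-2-yl)-9-(trimethylsilyl)non-2-en-8-yne)
Conditions: CBr4, PPh3, CH2Cl2, −20 °C
Reagents that add atoms: carbon tetrabromide, BrC(Br)(Br)Br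
Why: Appel bromination converts the primary allylic alcohol into the bromide under neutral conditions by SN2 at C11, without allylic transposition or loss of the alkynylsilane; the bromide is used at once.

Step 6
Reactants: 12 2,2,6-trimethyl-4H-1,3-dioxin-4-one; 13 2-(trimethylsilyl)ethanol
Product: 14 2-(trimethylsilyl)ethyl 3-oxobutanoate
Conditions: xylene, 140 °C (−acetone)
Reagents that add atoms: none
Why: Thermal retro-[4+2] fragmentation of the dioxinone gives acetylketene, which the alcohol traps (acetoacetylation), a standard preparation of acetoacetate esters.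

Step 7
Reactants: 14 2-(trimethylsilyl)ethyl 3-oxobutanoate; 11 allylic bromide
Product: 16 β-keto ester (TMSE (6E)-7,11,11-trimethyl-3-oxo-6-(prop-1-en-2-yl)-13-(trimethylsilyl)tridec-6-en-12-ynoate), via dilithium dianion 15 (not isolated)
Conditions: LDA (2.1 equiv), THF, −78 → 0 °C; then 11, 0 °C
Reagents that add atoms: none
Why: γ-Alkylation of an acetoacetate dianion, in which the more basic terminal carbanion attacks the primary allylic bromide by SN2 and forms the C11–C12 bond.

Step 8
Reactants: 16 β-keto ester
Product: 18 (2Z)-enol diethyl phosphate of 16, via sodium enolate 17 (not isolated)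
Conditions: NaH, Et2O, 0 °C; then ClP(O)(OEt)2, 0 °C → rt
Reagents that add atoms: diethyl chlorophosphate, CCOP(=O)(Cl)OCC
Why: O-phosphorylation of the chelated sodium enolate of the β-keto ester gives the (Z)-enol phosphate, which sets the geometry of the C13=C14 bond.

Step 9
Reactants: 18 enol phosphate
Product: 19 (13E)-enoate (TMSE (2E,6E)-3,7,11,11-tetramethyl-6-(prop-1-en-2-yl)-13-(trimethylsilyl)trideca-2,6-dien-12-ynoate)
Conditions: Me2CuLi (from MeLi and CuI), Et2O, −78 → −45 °C
Reagents that add atoms: lithium dimethylcuprate, [Li+].C[Cu-]C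
Why: Cuprate substitution of the enol phosphate (addition–elimination at C13) occurs with retention, so the new methyl (C16) ends cis to the ester and the 13E enoate results, while TMSE ester, diene and silylalkyne are inert at this temperature.

Step 10
Reactants: 19 (13E)-enoate
Product: 21 primary alcohol (C7–OH; racemic at C8), via trialkylborane 20 (not isolated)
Conditions: 9-BBN, THF, 0 °C → rt; then H2O2 (30 %), NaOAc (aq), 0 °C → rt
Reagents that add atoms: hydrogen peroxide, OO
Why: Hydroboration–oxidation with 9-BBN is selective for the 1,1-disubstituted terminal alkene over the tetrasubstituted alkene, the enoate and the silylalkyne and places oxygen on C7; the new C8 centre is formed racemic and is erased in step 13.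

Step 11
Reactants: 21 primary alcohol
Product: 22 terminal alkyne alcohol
Conditions: AgNO3 (0.2 equiv), acetone/H2O, rt
Reagents that add atoms: none
Why: Silver-catalysed protodesilylation of the alkynylsilane (through the silver acetylide) is neutral, so the TMSE ester, which base or stoichiometric fluoride could attack, and the alcohol survive.

Step 12
Reactants: 22 terminal alkyne alcohol
Product: 23 β,γ-unsaturated aldehyde (C7 aldehyde; racemic at C8)
Conditions: Dess–Martin periodinane, NaHCO3, CH2Cl2, 0 °C; used crude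
Reagents that add atoms: none
Why: Buffered Dess–Martin oxidation gives the α-methyl β,γ-unsaturated aldehyde without acid or base that could move the C9=C10 bond into conjugation.

Step 13
Reactants: 23 aldehyde; 24 isovaleric anhydride
Product: 26 (7E,9E)-dienyl isovalerate with terminal alkyne, via potassium dienolate 25 (not isolated)
Conditions: KHMDS, THF, −78 °C (23 added slowly); then 24, −78 → −20 °C
Reagents that add atoms: none
Why: Kinetic deprotonation at C8 and O-acylation of the potassium enolate by the anhydride (enol ester formation) should give the 7E ester, because the enolate oxygen settles anti to the bulky tetrasubstituted alkenyl group on C8, while the C9=C10 geometry is untouched.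

Step 14
Reactants: 26 dienyl isovalerate; 27 threo-butane-2,3-diol (whichever enantiomer leads to the 5α-H/10β-CH3 series in step 15)
Product: 29 (5Z,7E,9E,13E)-triene boronate (cycloaddition precursor), via catechol boronate 28 (not isolated)
Conditions: catecholborane (1.0 equiv), [Rh(cod)Cl]2 (1.5 mol %), P(i-Pr)3 (6 mol %), Et3N, cyclohexane, rt; then 27, rt
Reagents that add atoms: catecholborane, B1Oc2ccccc2O1
Why: Rhodium-catalysed anti-Markovnikov trans-hydroboration of the terminal alkyne through a rhodium vinylidene gives the (Z)-alkenylboronate (boron cis to C4), and transesterification of the labile catechol ester installs the chiral diol on boron.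

Step 15
Reactants: 29 (5Z,7E,9E,13E)-triene boronate
Product: 30 TMSE 6β-(trans-4,5-dimethyl-1,3,2-dioxaborolan-2-yl)-7α-(3-methylbutanoyloxy)labda-8,13E-dien-15-oate
Conditions: toluene (5 mM), BHT (cat.), sealed tube, 180 °C
Reagents that add atoms: none
Why: Proposed new method: on heating, the C7=C8–C9=C10 dienyl ester and the C5=C6 alkenylboronate combine in a concerted suprafacial [4+2] cycloaddition that forms C5–C10 and C6–C7 without any reagent; the closest known reactions are thermal type-1 intramolecular Diels–Alder cyclisations of 1,7,9-decatrienes to trans-decalins and Diels–Alder reactions of alkenylboronic esters that are followed by C–B oxidation. Ring B (C5–C10) is closed by the cycloaddition itself, and ring A (C1–C5 plus C10) closes as a fused six-membered ring because the C1–C4 tether, attached to the diene terminus C10, folds as a chair. C5 and C6 are fixed by the 5Z alkene (boron cis to C4, hence 5α-H and 6β-B), C7 and C10 by the 7E ester and the outside position of the tether on C10 (O7 cis to C1, hence 7α-O and 10β-CH3), and the trans-fused transition state with boron exo ties the two pairs together (6β-B trans to 7α-O). The step needs trans over cis fusion and attack on one diene face: the chair tether with the C4 gem-dimethyl group should favour trans fusion, while the diol on boron is the only source of the absolute sense. Its bias is unproven, so the two trans-fused diastereomers are separated at this stage, and the reaction is run dilute with a radical inhibitor because the inside C10 methyl slows the diene and allows a [1,5]-hydrogen shift to compete.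

Step 16
Reactants: 30 6β-boryl cycloadduct
Product: 31 TMSE 6β-hydroxy-7α-(3-methylbutanoyloxy)labda-8,13E-dien-15-oate
Conditions: H2O2 (30 %), aq NaHCO3, THF, 0 °C → rt
Reagents that add atoms: hydrogen peroxide, OO
Why: Oxidation of the boronic ester by 1,2-shift of C6 from boron to oxygen in the hydroperoxide ate complex occurs with retention and so delivers the axial 6β-alcohol, while the weakly basic medium should keep the anti-periplanar 7α-acyloxy group from being eliminated together with boron.

Step 17
Reactants: 31 6β-alcohol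
Product: 32 TMSE 6β-acetoxy-7α-(3-methylbutanoyloxy)labda-8,13E-dien-15-oate
Conditions: Ac2O, DMAP, pyridine, 50 °C
Reagents that add atoms: acetic anhydride, CC(=O)OC(C)=O
Why: DMAP-catalysed acylation (nucleophilic catalysis) should force the hindered axial 6β-alcohol to react, and the trans-diaxial 6β-OH/7α-ester arrangement blocks acyl migration.

Step 18
Reactants: 32 TMSE ester
Product: 33 6β-acetoxy-7α-(3-methylbutanoyloxy)labda-8,13E-dien-15-oic acid (target)
Conditions: TBAF, THF, 0 °C → rt; aq NH4Cl work-up
Reagents that add atoms: none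
Why: Fluoride attack on silicon triggers β-elimination (fragmentation) of the 2-(trimethylsilyl)ethyl ester to the carboxylate, ethene and Me3SiF, which leaves the acetate, the allylic isovalerate and both alkenes untouched.

Compound list

1 | 2,2-dimethylpent-4-enal | C=CCC(C)(C)C=O | starting material
2 | 1,1-dibromo-3,3-dimethylhexa-1,5-diene | C=CCC(C)(C)C=C(Br)Br | intermediate
3 | lithium 3,3-dimethylhex-5-en-1-yn-1-ide (not isolated) | [Li+].[C-]#CC(C)(C)CC=C | intermediate
4 | trimethyl(3,3-dimethylhex-5-en-1-yn-1-yl)silane | C=CCC(C)(C)C#C[Si](C)(C)C | intermediate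
5 | but-2-yn-1-ol | CC#CCO | starting material
6 | isopropenylmagnesium bromide (prop-1-en-2-ylmagnesium bromide) | CC(=C)[Mg]Br | starting material
7 | cyclic alkenylmagnesium alkoxide, 3-methyl-4-(prop-1-en-2-yl)-2,5-dihydro-1,2-oxamagnesole (not isolated) | CC1=C(C(C)=C)CO[Mg]1 | intermediate
8 | (2Z)-3-iodo-2-(prop-1-en-2-yl)but-2-en-1-ol (I cis to CH2OH) | OC/C(C(C)=C)=C(/C)I | intermediate
9 | 9-[4,4-dimethyl-6-(trimethylsilyl)hex-5-yn-1-yl]-9-borabicyclo[3.3.1]nonane (not isolated) | C[Si](C)(C)C#CC(C)(C)CCCB1C2CCCC1CCC2 | intermediate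
10 | (2Z)-3,7,7-trimethyl-2-(prop-1-en-2-yl)-9-(trimethylsilyl)non-2-en-8-yn-1-ol | OC/C(C(C)=C)=C(/C)CCCC(C)(C)C#C[Si](C)(C)C | intermediate
11 | (2Z)-1-bromo-3,7,7-trimethyl-2-(prop-1-en-2-yl)-9-(trimethylsilyl)non-2-en-8-yne | BrC/C(C(C)=C)=C(/C)CCCC(C)(C)C#C[Si](C)(C)C | intermediate
12 | 2,2,6-trimethyl-4H-1,3-dioxin-4-one | CC1=CC(=O)OC(C)(C)O1 | starting material
13 | 2-(trimethylsilyl)ethanol | C[Si](C)(C)CCO | starting material
14 | 2-(trimethylsilyl)ethyl 3-oxobutanoate | CC(=O)CC(=O)OCC[Si](C)(C)C | intermediate
15 | dilithium 1,3-dianion of 14 (not isolated) | [Li+].[Li+].[CH2-]C(=O)[CH-]C(=O)OCC[Si](C)(C)C | intermediate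
16 | 2-(trimethylsilyl)ethyl (6E)-7,11,11-trimethyl-3-oxo-6-(prop-1-en-2-yl)-13-(trimethylsilyl)tridec-6-en-12-ynoate | C[Si](C)(C)CCOC(=O)CC(=O)CC/C(C(C)=C)=C(/C)CCCC(C)(C)C#C[Si](C)(C)C | intermediate
17 | sodium (Z)-enolate of 16 (not isolated) | C[Si](C)(C)CCOC(=O)/C=C(\[O-])CC/C(C(C)=C)=C(/C)CCCC(C)(C)C#C[Si](C)(C)C.[Na+] | intermediate
18 | 2-(trimethylsilyl)ethyl (2Z,6E)-3-[(diethoxyphosphoryl)oxy]-7,11,11-trimethyl-6-(prop-1-en-2-yl)-13-(trimethylsilyl)trideca-2,6-dien-12-ynoate | C[Si](C)(C)CCOC(=O)/C=C(\OP(=O)(OCC)OCC)CC/C(C(C)=C)=C(/C)CCCC(C)(C)C#C[Si](C)(C)C | intermediate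
19 | 2-(trimethylsilyl)ethyl (2E,6E)-3,7,11,11-tetramethyl-6-(prop-1-en-2-yl)-13-(trimethylsilyl)trideca-2,6-dien-12-ynoate | C[Si](C)(C)CCOC(=O)/C=C(\C)CC/C(C(C)=C)=C(/C)CCCC(C)(C)C#C[Si](C)(C)C | intermediate
20 | B-alkyl-9-BBN adduct of 19 with boron on C7 (not isolated; racemic at C8) | C[Si](C)(C)CCOC(=O)/C=C(\C)CC/C(C(C)CB1C2CCCC1CCC2)=C(/C)CCCC(C)(C)C#C[Si](C)(C)C | intermediate
21 | 2-(trimethylsilyl)ethyl (2E,6E)-6-(1-hydroxypropan-2-yl)-3,7,11,11-tetramethyl-13-(trimethylsilyl)trideca-2,6-dien-12-ynoate (racemic at C8) | C[Si](C)(C)CCOC(=O)/C=C(\C)CC/C(C(C)CO)=C(/C)CCCC(C)(C)C#C[Si](C)(C)C | intermediate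
22 | 2-(trimethylsilyl)ethyl (2E,6E)-6-(1-hydroxypropan-2-yl)-3,7,11,11-tetramethyltrideca-2,6-dien-12-ynoate (racemic at C8) | C[Si](C)(C)CCOC(=O)/C=C(\C)CC/C(C(C)CO)=C(/C)CCCC(C)(C)C#C | intermediate
23 | 2-(trimethylsilyl)ethyl (2E,6E)-3,7,11,11-tetramethyl-6-(1-oxopropan-2-yl)trideca-2,6-dien-12-ynoate (racemic at C8) | C[Si](C)(C)CCOC(=O)/C=C(\C)CC/C(C(C)C=O)=C(/C)CCCC(C)(C)C#C | intermediate
24 | isovaleric anhydride (3-methylbutanoic anhydride) | CC(C)CC(=O)OC(=O)CC(C)C | starting material
25 | potassium (7E)-dienolate of 23 (not isolated) | C#CC(C)(C)CCC/C(C)=C(CC/C(C)=C/C(=O)OCC[Si](C)(C)C)/C(C)=C/[O-].[K+] | intermediate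
26 | 2-(trimethylsilyl)ethyl (2E,6E)-3,7,11,11-tetramethyl-6-[(1E)-1-(3-methylbutanoyloxy)prop-1-en-2-yl]trideca-2,6-dien-12-ynoate | C#CC(C)(C)CCC/C(C)=C(CC/C(C)=C/C(=O)OCC[Si](C)(C)C)/C(C)=C/OC(=O)CC(C)C | intermediate
27 | threo-butane-2,3-diol (one enantiomer; the diol is drawn without stereodescriptors here and in 29, 30, F3 and F4) | CC(O)C(C)O | starting material
28 | catechol (Z)-alkenylboronate, 2-alkenyl-1,3,2-benzodioxaborole analogue of 29 (not isolated) | B1(Oc2ccccc2O1)/C=C\C(C)(C)CCC/C(C)=C(CC/C(C)=C/C(=O)OCC[Si](C)(C)C)/C(C)=C/OC(=O)CC(C)C | intermediate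
29 | 2-(trimethylsilyl)ethyl (2E,6E,12Z)-13-(trans-4,5-dimethyl-1,3,2-dioxaborolan-2-yl)-3,7,11,11-tetramethyl-6-[(1E)-1-(3-methylbutanoyloxy)prop-1-en-2-yl]trideca-2,6,12-trienoate; labdane numbering (5Z,7E,9E,13E) | B1(OC(C)C(C)O1)/C=C\C(C)(C)CCC/C(C)=C(CC/C(C)=C/C(=O)OCC[Si](C)(C)C)/C(C)=C/OC(=O)CC(C)C | intermediate
30 | 2-(trimethylsilyl)ethyl 6β-(trans-4,5-dimethyl-1,3,2-dioxaborolan-2-yl)-7α-(3-methylbutanoyloxy)labda-8,13E-dien-15-oate (5α-H, 10β-CH3) | B1(OC(C)C(C)O1)[C@@H]2[C@@H](OC(=O)CC(C)C)C(C)=C(CC/C(C)=C/C(=O)OCC[Si](C)(C)C)[C@@]3(C)CCCC(C)(C)[C@H]23 | intermediate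
31 | 2-(trimethylsilyl)ethyl 6β-hydroxy-7α-(3-methylbutanoyloxy)labda-8,13E-dien-15-oate | O[C@@H]1[C@@H](OC(=O)CC(C)C)C(C)=C(CC/C(C)=C/C(=O)OCC[Si](C)(C)C)[C@@]2(C)CCCC(C)(C)[C@H]12 | intermediate
32 | 2-(trimethylsilyl)ethyl 6β-acetoxy-7α-(3-methylbutanoyloxy)labda-8,13E-dien-15-oate | CC(=O)O[C@@H]1[C@@H](OC(=O)CC(C)C)C(C)=C(CC/C(C)=C/C(=O)OCC[Si](C)(C)C)[C@@]2(C)CCCC(C)(C)[C@H]12 | intermediate
33 | 6β-acetoxy-7α-(3-methylbutanoyloxy)labda-8,13E-dien-15-oic acid (5α-H, 10β-CH3) | CC(=O)O[C@@H]1[C@@H](OC(=O)CC(C)C)C(C)=C(CC/C(C)=C/C(=O)O)[C@@]2(C)CCCC(C)(C)[C@H]12 | target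

Total step count: 18 (17 on the carbon skeleton plus the preparation of reagent 14 in step 6).
Longest linear sequence: 16 steps (from 1 to 33 through steps 1, 2, 4, 5 and 7–18).

Steps most likely to fail

Step 15 (the step labelled as a proposed new method). The remote diol on boron may discriminate the two diene faces only weakly, so both trans-fused diastereomers form. This comes on top of a slow cycloaddition of the twisted diene, in which cis-fusion and a [1,5]-hydrogen shift from the C10 methyl group can compete. The fallback uses known chemistry only: boronic ester exchange, separation of covalent diastereomers and peroxide oxidation. It sets out from 30 obtained as a mixture of diastereomers. Transesterification with (1S,2S,3R,5S)-(+)-pinanediol in toluene at 60 °C, driven by the greater stability of pinanediol boronates, should give the (+)-pinanediol boronate of the cycloadduct F1 together with its diastereomer. These esters are robust on silica and are to be separated by chromatography or crystallisation. Oxidation of pure F1 under the conditions of step 16 comes back to the route at 31.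

Step 14. The late trans-hydroboration may lose its Z-selectivity through rhodium hydride isomerisation or competing syn-addition, and the borane may attack the enol ester. The fallback gives up the Z-alkene and corrects C6 after the cycloaddition; it sets out from 26 and comes back at 31.
- Ordinary syn-hydroboration of 26 with catecholborane (catalytic dicyclohexylborane, THF, rt) should give the (E)-alkenyl catechol boronate F2.
- Exchange with 27 (enantiomer as required for F4) then gives the (5E)-isomer of the triene boronate F3.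
- Heating as in step 15 should place boron endo and equatorial, giving the 6α-boryl cycloadduct F4. This also relieves the 1,3-diaxial crowding of the boron-exo transition state and removes the anti-periplanar B/O arrangement that threatens step 16. The diastereomers are separated as in the main route.
- Oxidation with H2O2/NaHCO3 gives the 6α-alcohol F5, and Dess–Martin oxidation gives the 6-ketone F6.
- Reduction with NaBH4 (MeOH/CH2Cl2, −40 °C) should deliver hydride from the open α face, because the β face is blocked by the axial methyl groups on C4 and C10, and so give 31.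

Step 13. Deprotonation of the crowded aldehyde may scramble the geometry at C7=C8, move the C9=C10 bond into conjugation through the dienolate, or lead to self-aldol addition. The fallback separates enolisation from acylation; it sets out from 23 and comes back at 26. Soft enolisation with TESOTf and Et3N (CH2Cl2, −78 °C) should give the triethylsilyl dienol ether F7, which can be isolated and enriched in the 7E isomer. Fluoride-catalysed O-acyl exchange with anhydride 24 (catalytic TBAT, THF, −20 °C) then converts the silyl enol ether into 26.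

Further compounds

F1 | step 15 | 2-(trimethylsilyl)ethyl 6β-[(+)-pinanediolatoboryl]-7α-(3-methylbutanoyloxy)labda-8,13E-dien-15-oate (boronate of (1S,2S,3R,5S)-pinane-2,3-diol) | B1(O[C@@H]2C[C@@H]3C[C@@H](C3(C)C)[C@]2(C)O1)[C@@H]4[C@@H](OC(=O)CC(C)C)C(C)=C(CC/C(C)=C/C(=O)OCC[Si](C)(C)C)[C@@]5(C)CCCC(C)(C)[C@H]45
F2 | step 14 | (E)-alkenyl catechol boronate, (5E)-isomer of 28 | B1(Oc2ccccc2O1)/C=C/C(C)(C)CCC/C(C)=C(CC/C(C)=C/C(=O)OCC[Si](C)(C)C)/C(C)=C/OC(=O)CC(C)C
F3 | step 14 | (5E,7E,9E,13E)-triene boronate, (5E)-isomer of 29 | B1(OC(C)C(C)O1)/C=C/C(C)(C)CCC/C(C)=C(CC/C(C)=C/C(=O)OCC[Si](C)(C)C)/C(C)=C/OC(=O)CC(C)C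
F4 | step 14 | 2-(trimethylsilyl)ethyl 6α-(trans-4,5-dimethyl-1,3,2-dioxaborolan-2-yl)-7α-(3-methylbutanoyloxy)labda-8,13E-dien-15-oate | B1(OC(C)C(C)O1)[C@H]2[C@@H](OC(=O)CC(C)C)C(C)=C(CC/C(C)=C/C(=O)OCC[Si](C)(C)C)[C@@]3(C)CCCC(C)(C)[C@H]23
F5 | step 14 | 2-(trimethylsilyl)ethyl 6α-hydroxy-7α-(3-methylbutanoyloxy)labda-8,13E-dien-15-oate | O[C@H]1[C@@H](OC(=O)CC(C)C)C(C)=C(CC/C(C)=C/C(=O)OCC[Si](C)(C)C)[C@@]2(C)CCCC(C)(C)[C@H]12
F6 | step 14 | 2-(trimethylsilyl)ethyl 7α-(3-methylbutanoyloxy)-6-oxolabda-8,13E-dien-15-oate | O=C1[C@@H](OC(=O)CC(C)C)C(C)=C(CC/C(C)=C/C(=O)OCC[Si](C)(C)C)[C@@]2(C)CCCC(C)(C)[C@H]12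
F7 | step 13 | triethylsilyl (7E)-dienol ether of aldehyde 23 | C#CC(C)(C)CCC/C(C)=C(CC/C(C)=C/C(=O)OCC[Si](C)(C)C)/C(C)=C/O[Si](CC)(CC)CC
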